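**Strategy.** Ring A (C1–C5, C10) is not cyclised directly: it is made by a stereospecific Meinwald/semipinacol ring contraction of a cycloheptene oxide. A trans-fused 6–7 bicycle, obtained from (R)-carvone by double α′-alkylation and ring-closing metathesis, carries a 4β,19β-epoxide; Lewis acid opening at tertiary C4 and 1,2-shift of C3 contracts the seven-membered ring to ring A and creates, in one operation, the quaternary C4 next to ring-fusion C5 with its equatorial C18 methyl and axial C19 at the aldehyde level. C19 then delivers the 6β-oxygen by iodolactonisation, and an (R)-diynyl carbinol furnishes C11–C16 and both spiro rings.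

Key step: step 5

Remark: labdane numbering and the α/β descriptors of the target are used for all intermediates. The C9 carbinol configuration in 21–23 (drawn as the expected epimer) and the enone geometry in 24–25 are inconsequential, because both are erased before C9 is set in step 17.

## Route

Step 1
Reactants: 1 (R)-(−)-carvone
Product: 2 6-methylcarvone (C6 epimer mixture)
Conditions: LDA, THF, −78 °C; MeI, −78 → 0 °C
Reagents that add atoms: iodomethane, CI
Why: Kinetic α′-deprotonation of the enone (carvone C6, the future C10) and SN2 methylation; the new centre is not controlled and need not be, because it is re-enolised in step 2.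

Step 2
Reactants: 2 6-methylcarvone; 3 5-iodopent-1-ene
Product: 4 6-methyl-6-(pent-4-enyl)carvone (pentenyl trans to isopropenyl)
Conditions: LDA, THF/DMPU, −78 °C; 3, −78 → 23 °C
Reagents that add atoms: none
Why: Enolate alkylation in which the iodide approaches anti to the adjacent isopropenyl group at C5, so the chain (future C1–C3 and C19) ends trans and the C10 methyl cis to isopropenyl, which fixes the trans relationship of C5-H and C10-CH3.

Step 3
Reactants: 4 dialkylated carvone
Product: 5 trans-fused 6–7 dienone (C4=C19 cycloheptene)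
Conditions: Grubbs second-generation catalyst (5 mol %), CH2Cl2 (5 mM), 40 °C
Reagents that add atoms: none
Why: Ring-closing metathesis of the terminal alkene onto the 1,1-disubstituted isopropenyl group should give the trisubstituted cycloheptene, while the conjugated trisubstituted enone alkene is inert to the ruthenium carbene.

Step 4
Reactants: 5 bicyclic dienone
Product: 7 4β,19β-epoxide of 5, via bromohydrin 6 (not isolated)
Conditions: NBS, THF/H2O (3:1), 0 °C; then K2CO3, MeOH, 23 °C
Reagents that add atoms: water, O (N-bromosuccinimide, O=C1CCC(=O)N1Br, supplies only the bromine of intermediate 6)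
Why: Bromohydrin formation on the only electron-rich alkene (bromonium on the less hindered α face, anti opening by water at tertiary C4, as in hypobromous acid additions to Δ5-steroids) followed by intramolecular SN2 closure with inversion at C19 should place the epoxide oxygen on the β face.

Step 5
Reactants: 7 4β,19β-epoxide
Product: 8 9-oxo-11,12,13,14,15,16-hexanorlabd-7-en-19-al (trans-decalin with 4α-CH3 and 4β-CHO)
Conditions: methylaluminium bis(4-bromo-2,6-di-tert-butylphenoxide) (MABR, 20 mol %), CH2Cl2, −78 → −20 °C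
Reagents that add atoms: none
Why: Coordination of the bulky aluminium Lewis acid to the epoxide oxygen ionises the tertiary C4–O bond, and the C3–C19 ring bond migrates to C4 from the face opposite the departing oxygen while C19 becomes the aldehyde carbon; this is a Meinwald (epoxide-to-aldehyde semipinacol) rearrangement, closest in type to the contraction of 1-methylcycloalkene oxides to 1-methylcycloalkanecarbaldehydes. The six-membered ring A (C1–C5, C10) is closed by this suprafacial 1,2-alkyl shift, which contracts the cycloheptane by one atom; no other ring is formed. The only new stereocentre, quaternary C4, is set stereospecifically by the epoxide configuration: inversion at C4 places the new C4–C3 bond on the α side and leaves C19 (CHO) axial β and C18 equatorial α. The step needs cleavage at C4 rather than C19, which the tertiary centre secures, and ring-bond rather than hydride migration from C19, which the bulky Lewis acid (biased towards the alkyl-shift, aldehyde-forming manifold) and the relief of cycloheptene-oxide strain should secure. The enone and the C5 and C10 centres are spectators.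

Step 6
Reactants: 8 enone aldehyde
Product: 9 9-oxo-hexanorlabd-7-en-19-oic acid
Conditions: NaClO2, NaH2PO4, 2-methylbut-2-ene, t-BuOH/H2O, 0 → 23 °C
Reagents that add atoms: sodium chlorite, [Na+].[O-]Cl=O
Why: Pinnick oxidation of the non-enolisable neopentyl aldehyde to the acid should leave the enone untouched.

Step 7
Reactants: 9 enone acid
Product: 11 7α-iodo-9-oxo-hexanorlabdan-19,6β-olide (C8 epimers), via deconjugated keto acid 10 (not isolated)
Conditions: LDA (2.5 equiv), THF, −78 °C; AcOH, −78 °C; then I2, NaHCO3, MeCN/H2O, 0 °C, dark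
Reagents that add atoms: iodine, II
Why: Kinetic α-protonation (C8) of the extended dienolate deconjugates the enone to the C6=C7 alkene, and iodolactonisation then proceeds by anti addition with the axial 4β-carboxylate attacking C6 from the β face (γ-lactone, trans-diaxial to the 7α-iodide), which sets C6.

Step 8
Reactants: 11 iodolactone
Product: 13 9-oxo-hexanorlabdan-19,6β-olide (8α-CH3), via C8-epimeric ketolactone 12 (not isolated)
Conditions: Bu3SnH, AIBN (cat.), PhMe, 80 °C; then DBU, 80 °C
Reagents that add atoms: none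
Why: Tin hydride radical dehalogenation removes the 7α-iodide, and base-mediated enolisation at C8 should funnel both C8 epimers to the equatorial 8α-methyl isomer, which avoids the 1,3-diaxial clash with the C10 methyl.

Step 9
Reactants: 14 (triisopropylsilyl)acetylene; 15 dimethyl oxalate
Product: 16 methyl 2-oxo-4-(triisopropylsilyl)but-3-ynoate
Conditions: n-BuLi, THF, −78 °C; cannulate into 15 (3 equiv), THF, −78 °C; aq. NH4Cl
Reagents that add atoms: none
Why: Acylation of the lithium acetylide with excess oxalate under inverse addition should stop at the α-keto ester, because the tetrahedral intermediate collapses only on work-up.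

Step 10
Reactants: 16 alkynyl keto ester; 17 (trimethylsilyl)acetylene
Product: 18 methyl (2R)-2-hydroxy-4-(triisopropylsilyl)-2-[(trimethylsilyl)ethynyl]but-3-ynoate
Conditions: Zn(OTf)2 (20 mol %), 2-(dimethylamino)-1-(4-nitrophenyl)-3-(tert-butyldimethylsilyloxy)propan-1-ol (22 mol %, the antipode that delivers the R carbinol), Et3N (30 mol %), PhMe, 50 °C, sealed
Reagents that add atoms: none
Why: Catalytic enantioselective alkynylation of an α-keto ester by a zinc acetylide formed in situ, in which two-point binding of the keto ester to the chiral zinc complex differentiates its faces and creates the C13 carbinol centre.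

Step 11
Reactants: 18 bis-silyl diynyl carbinol
Product: 19 methyl (2R)-2-ethynyl-2-hydroxy-4-(triisopropylsilyl)but-3-ynoate
Conditions: K2CO3 (0.1 equiv), MeOH, 0 °C
Reagents that add atoms: none
Why: Methanolysis cleaves the C(sp)–SiMe3 bond selectively, because the bulky triisopropylsilyl alkyne is inert to carbonate in methanol.

Step 12
Reactants: 19 hydroxy ester
Product: 20 methyl (2R)-2-ethynyl-2-(triethylsilyloxy)-4-(triisopropylsilyl)but-3-ynoate
Conditions: TESOTf, 2,6-lutidine, CH2Cl2, −78 → 0 °C
Reagents that add atoms: triethylsilyl trifluoromethanesulfonate, CC[Si](CC)(CC)OS(=O)(=O)C(F)(F)F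
Why: Silyl triflate silylation of the tertiary alcohol gives an acid-labile ether that blocks the C13 oxygen during the coupling and the later 1,3-transposition.

Step 13
Reactants: 13 ketolactone; 20 fragment alkyne
Product: 21 C9 propargylic alcohol (9β-OH expected) carrying the 19,6β-lactone and the C13 ester
Conditions: 20, LiHMDS, THF, −78 °C; CeCl3, −78 °C; 13, −78 → −20 °C; aq. NH4Cl
Reagents that add atoms: none
Why: 1,2-Addition of the weakly basic cerium acetylide to the C9 ketone should outrun attack on the neopentyl lactone and the quaternary ester, and it is expected from the α (axial) face.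

Step 14
Reactants: 21 lactone ester
Product: 22 6β,9,16,19-tetraol (13-OTES, 15-TIPS)
Conditions: LiBH4, THF, MeOH (cat.), 0 → 40 °C; pH 7 buffer
Reagents that add atoms: none
Why: Borohydride reduction converts the γ-lactone to the 6β,19-diol and the methyl ester to the C16 alcohol in one operation without touching the alkynes or silyl groups.

Step 15
Reactants: 22 tetraol
Product: 23 16,19-bis(tert-butyldiphenylsilyl) ether
Conditions: TBDPSCl (2.4 equiv), imidazole, DMF, 0 → 23 °C
Reagents that add atoms: tert-butyl(chloro)diphenylsilane, CC(C)(C)[Si](Cl)(c1ccccc1)c1ccccc1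
Why: The bulky silyl chloride should protect only the two primary hydroxyls, leaving free the tertiary 9-OH and the axial 6β-OH, which cannot bridge to C9 without a boat ring B.

Step 16
Reactants: 23 propargylic alcohol
Product: 24 C9=C11 enone with C12 ketone
Conditions: MoO2(acac)2 (5 mol %), Ph3PAuCl (2 mol %), AgOTf (2 mol %), PhMe, 23 °C
Reagents that add atoms: none
Why: Meyer–Schuster rearrangement by oxo-molybdenum 1,3-transposition of the free tertiary propargylic alcohol (gold activating the alkyne) moves oxygen from C9 to C12 regiospecifically, since the C13 oxygen is silylated, and avoids the cationic Rupe pathway.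

Step 17
Reactants: 24 enone
Product: 26 spiro tetrahydrofuran-3-one (9α,13-epoxide), via hydroxy enone 25 (not isolated)
Conditions: TsOH·H2O (20 mol %), MeOH/CH2Cl2 (1:4), 0 → 23 °C
Reagents that add atoms: none
Why: Acid cleaves the tertiary triethylsilyl ether and the freed C13 hydroxyl adds to C9 of the protonated enone (5-endo-trig oxa-Michael, as in the classical butynediol-to-tetrahydrofuran-3-one cyclisation) from the α face, axial and anti to the C10 methyl, which sets the spiro centre C9 while C13 is untouched.

Step 18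
Reactants: 26 protected spiro ketone
Product: 27 (13R)-9α,13-epoxy-6β,16,19-trihydroxylabd-14-yn-12-one
Conditions: TBAF, AcOH (1:1), THF, 0 → 23 °C
Reagents that add atoms: none
Why: Buffered fluoride removes both silyl ethers and the alkynyl triisopropylsilyl group in one operation, and the buffer suppresses retro-aldol loss of the C16 hydroxymethyl group.

Step 19
Reactants: 27 alkynyl triol
Product: 28 target
Conditions: Mo(CO)6 (30 mol %), Et3N, Et2O, hν (350 nm), 23 °C
Reagents that add atoms: none
Why: Molybdenum-vinylidene alkynol cycloisomerisation (endo attack of the homopropargylic C16 hydroxyl on terminal C15) closes the 2,3-dihydrofuran under basic conditions, and only the C16 hydroxyl is positioned to cyclise.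

## Compound list

1 | (R)-(−)-carvone, (5R)-2-methyl-5-(prop-1-en-2-yl)cyclohex-2-en-1-one | CC1=CC[C@H](CC1=O)C(C)=C | starting material
2 | 6-methylcarvone, (5R)-2,6-dimethyl-5-(prop-1-en-2-yl)cyclohex-2-en-1-one, C6 epimer mixture | CC1=CC[C@H](C(C)C1=O)C(C)=C | intermediate
3 | 5-iodopent-1-ene | C=CCCCI | starting material
4 | (5S,6S)-2,6-dimethyl-6-(pent-4-en-1-yl)-5-(prop-1-en-2-yl)cyclohex-2-en-1-one | CC1=CC[C@@H](C(C)=C)[C@](C)(CCCC=C)C1=O | intermediate
5 | trans-fused 6–7 dienone, 3,4a,9-trimethyl-1,4a,5,6,7,9a-hexahydro-4H-benzo[7]annulen-4-one (4a-CH3 β, 9a-H α; C4=C19 alkene) | CC1=CC[C@H]2C(C)=CCCC[C@]2(C)C1=O | intermediate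
6 | bromohydrin of 5 (4β-OH, 19α-Br) | CC1=CC[C@H]2[C@@](C)(O)[C@H](Br)CCC[C@]2(C)C1=O | intermediate
7 | 4β,19β-epoxide of 5 (oxygen cis to the angular methyl) | CC1=CC[C@H]2[C@@]3(C)O[C@H]3CCC[C@]2(C)C1=O | intermediate
8 | 9-oxo-11,12,13,14,15,16-hexanorlabd-7-en-19-al | CC1=CC[C@H]2[C@@](C)(C=O)CCC[C@]2(C)C1=O | intermediate
9 | 9-oxo-11,12,13,14,15,16-hexanorlabd-7-en-19-oic acid | CC1=CC[C@H]2[C@@](C)(C(=O)O)CCC[C@]2(C)C1=O | intermediate
10 | 9-oxo-11,12,13,14,15,16-hexanorlabd-6-en-19-oic acid, C8 epimer mixture | CC1C=C[C@H]2[C@@](C)(C(=O)O)CCC[C@]2(C)C1=O | intermediate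
11 | 7α-iodo-9-oxo-11,12,13,14,15,16-hexanorlabdan-19,6β-olide, C8 epimer mixture | CC1[C@H](I)[C@H]2OC(=O)[C@@]3(C)CCC[C@@](C)([C@@H]23)C1=O | intermediate
12 | 9-oxo-11,12,13,14,15,16-hexanorlabdan-19,6β-olide, C8 epimer mixture | CC1C[C@H]2OC(=O)[C@@]3(C)CCC[C@@](C)([C@@H]23)C1=O | intermediate
13 | 9-oxo-11,12,13,14,15,16-hexanorlabdan-19,6β-olide (8α-CH3, 8β-H) | C[C@@H]1C[C@H]2OC(=O)[C@@]3(C)CCC[C@@](C)([C@@H]23)C1=O | intermediate
14 | (triisopropylsilyl)acetylene | C#C[Si](C(C)C)(C(C)C)C(C)C | starting material
15 | dimethyl oxalate | COC(=O)C(=O)OC | starting material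
16 | methyl 2-oxo-4-(triisopropylsilyl)but-3-ynoate | COC(=O)C(=O)C#C[Si](C(C)C)(C(C)C)C(C)C | intermediate
17 | (trimethylsilyl)acetylene | C#C[Si](C)(C)C | starting material
18 | methyl (2R)-2-hydroxy-4-(triisopropylsilyl)-2-[(trimethylsilyl)ethynyl]but-3-ynoate | C[Si](C)(C)C#C[C@](O)(C(=O)OC)C#C[Si](C(C)C)(C(C)C)C(C)C | intermediate
19 | methyl (2R)-2-ethynyl-2-hydroxy-4-(triisopropylsilyl)but-3-ynoate | C#C[C@](O)(C(=O)OC)C#C[Si](C(C)C)(C(C)C)C(C)C | intermediate
20 | methyl (2R)-2-ethynyl-2-(triethylsilyloxy)-4-(triisopropylsilyl)but-3-ynoate | C#C[C@](O[Si](CC)(CC)CC)(C(=O)OC)C#C[Si](C(C)C)(C(C)C)C(C)C | intermediate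
21 | methyl (13R)-9β-hydroxy-13-(triethylsilyloxy)-15-(triisopropylsilyl)-19,6β-olidolabda-11,14-diyn-16-oate | C[C@@H]1C[C@H]2OC(=O)[C@@]3(C)CCC[C@@](C)([C@@H]23)[C@]1(O)C#C[C@](O[Si](CC)(CC)CC)(C(=O)OC)C#C[Si](C(C)C)(C(C)C)C(C)C | intermediate
22 | (13R)-13-(triethylsilyloxy)-15-(triisopropylsilyl)labda-11,14-diyne-6β,9β,16,19-tetraol | C[C@@H]1C[C@@H](O)[C@H]2[C@@](C)(CO)CCC[C@]2(C)[C@]1(O)C#C[C@](O[Si](CC)(CC)CC)(CO)C#C[Si](C(C)C)(C(C)C)C(C)C | intermediate
23 | 16,19-bis(tert-butyldiphenylsilyl) ether of 22 | C[C@@H]1C[C@@H](O)[C@H]2[C@@](C)(CO[Si](c3ccccc3)(c3ccccc3)C(C)(C)C)CCC[C@]2(C)[C@]1(O)C#C[C@](O[Si](CC)(CC)CC)(CO[Si](c1ccccc1)(c1ccccc1)C(C)(C)C)C#C[Si](C(C)C)(C(C)C)C(C)C | intermediate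
24 | (13R)-6β-hydroxy-16,19-bis(tert-butyldiphenylsilyloxy)-13-(triethylsilyloxy)-15-(triisopropylsilyl)labd-9(11)-en-14-yn-12-one | C[C@@H]1C[C@@H](O)[C@H]2[C@@](C)(CO[Si](c3ccccc3)(c3ccccc3)C(C)(C)C)CCC[C@]2(C)C1=CC(=O)[C@](O[Si](CC)(CC)CC)(CO[Si](c1ccccc1)(c1ccccc1)C(C)(C)C)C#C[Si](C(C)C)(C(C)C)C(C)C | intermediate
25 | 13-hydroxy analogue of 24 (triethylsilyl group removed) | C[C@@H]1C[C@@H](O)[C@H]2[C@@](C)(CO[Si](c3ccccc3)(c3ccccc3)C(C)(C)C)CCC[C@]2(C)C1=CC(=O)[C@](O)(CO[Si](c1ccccc1)(c1ccccc1)C(C)(C)C)C#C[Si](C(C)C)(C(C)C)C(C)C | intermediate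
26 | (13R)-9α,13-epoxy-6β-hydroxy-16,19-bis(tert-butyldiphenylsilyloxy)-15-(triisopropylsilyl)labd-14-yn-12-one | C[C@@H]1C[C@@H](O)[C@H]2[C@@](C)(CO[Si](c3ccccc3)(c3ccccc3)C(C)(C)C)CCC[C@]2(C)[C@@]12CC(=O)[C@](CO[Si](c1ccccc1)(c1ccccc1)C(C)(C)C)(C#C[Si](C(C)C)(C(C)C)C(C)C)O2 | intermediate
27 | (13R)-9α,13-epoxy-6β,16,19-trihydroxylabd-14-yn-12-one | C[C@@H]1C[C@@H](O)[C@H]2[C@@](C)(CO)CCC[C@]2(C)[C@@]12CC(=O)[C@](CO)(C#C)O2 | intermediate
28 | (13R)-9α,13:15,16-diepoxy-6β,19-dihydroxylabd-14-en-12-one | C[C@@H]1C[C@@H](O)[C@H]2[C@@](C)(CO)CCC[C@]2(C)[C@@]12CC(=O)[C@]1(C=COC1)O2 | target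

## Summary and risks

Total step count: 19. Longest linear sequence: 15 (steps 1–8 and 13–19, from carvone).

**Step 5 (key step, fed by step 4).** A 1,2-hydride shift from C19 may compete and give a ring-retained cycloheptanone; a free C4 cation may erode stereospecificity; and incomplete β-facial selectivity in step 4 would pass into C4 epimers. The fallback sets out from 5 and comes back at 8. Peracid epoxidation of 5 (mCPBA, NaHCO3, CH2Cl2) on the less hindered face should give the 4α,19α-epoxide F1. Lithium bromide–HMPA in benzene at 80 °C should open F1 at C4 with inversion to the lithium alkoxide of the 4β-bromo-19α-ol F2. In F2 the C3–C19 bond, anti-periplanar to bromide, migrates with a second inversion to give 8. Two inversions on the α-epoxide give the same C4 configuration as one inversion on the β-epoxide, and the halohydrin pathway has no hydride-shift channel from a free cation.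

**Step 10.** The two groups flanking the keto carbonyl differ little beyond the ester, so facial discrimination, and hence enantiomeric purity at C13, may be insufficient. If the sense of induction is opposite, exchanging the silyl groups of the two alkyne partners inverts it. The fallback sets out from 16 and comes back at 19. Transesterification of 16 with (1R,2S,5R)-8-phenylmenthol (DMAP cat., PhMe, reflux) should give the 8-phenylmenthyl keto ester F3. Addition of (trimethylsilyl)ethynylmagnesium bromide (THF, −78 °C) to the chelated keto ester, one face of which is shielded by the phenyl ring, should give the (2R)-carbinol ester F4. NaOMe in MeOH then removes the alkynyl trimethylsilyl group and exchanges the auxiliary for methyl, returning 19.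

**Step 13.** Addition of a branched acetylide to the doubly α-branched C9 ketone may be slow, so that enolisation at C8 or attack on the lactone or ester competes. The fallback sets out from 13 and comes back at 21; it changes the order of bond formation. Ethynylmagnesium bromide with CeCl3 (THF, −78 → 0 °C), the smallest possible nucleophile, should give the 9-ethynyl carbinol lactone F5. The terminal alkyne of F5 is then added to keto ester 16 under the zinc triflate/amino alcohol conditions of step 10 (catalyst-controlled C13) to give the C13-hydroxy ester F6. TESOTf/2,6-lutidine at −78 °C silylates the less hindered C13 hydroxyl of F6 to give 21.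

Further compounds
F1 | step 5 | 4α,19α-epoxide of dienone 5 | CC1=CC[C@H]2[C@]3(C)O[C@@H]3CCC[C@]2(C)C1=O
F2 | step 5 | 4β-bromo-19α-hydroxy derivative of 5 (lithium alkoxide in situ) | CC1=CC[C@H]2[C@@](C)(Br)[C@H](O)CCC[C@]2(C)C1=O
F3 | step 10 | (1R,2S,5R)-8-phenylmenthyl 2-oxo-4-(triisopropylsilyl)but-3-ynoate | C[C@@H]1CC[C@H]([C@@H](C1)OC(=O)C(=O)C#C[Si](C(C)C)(C(C)C)C(C)C)C(C)(C)c1ccccc1
F4 | step 10 | (1R,2S,5R)-8-phenylmenthyl (2R)-2-hydroxy-4-(triisopropylsilyl)-2-[(trimethylsilyl)ethynyl]but-3-ynoate | C[C@@H]1CC[C@H]([C@@H](C1)OC(=O)[C@@](O)(C#C[Si](C)(C)C)C#C[Si](C(C)C)(C(C)C)C(C)C)C(C)(C)c1ccccc1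
F5 | step 13 | 9α-ethynyl-9β-hydroxy-11,12,13,14,15,16-hexanorlabdan-19,6β-olide | C[C@@H]1C[C@H]2OC(=O)[C@@]3(C)CCC[C@@](C)([C@@H]23)[C@]1(O)C#C
F6 | step 13 | methyl (13R)-9β,13-dihydroxy-15-(triisopropylsilyl)-19,6β-olidolabda-11,14-diyn-16-oate | C[C@@H]1C[C@H]2OC(=O)[C@@]3(C)CCC[C@@](C)([C@@H]23)[C@]1(O)C#C[C@](O)(C(=O)OC)C#C[Si](C(C)C)(C(C)C)C(C)C
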